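**Retrosynthetic overview**
1. Target 19 ⇐ double C-prenylation of the last enolisable ring carbon of spiro trione diol 16 (prenyl groups go on last, after all alkene chemistry).
2. 16 ⇐ spiro ketone 13: the C3' carbinol by methyl addition to the ring C ketone, the C7' carbinol by Markovnikov hydration of an exocyclic methylene.
3. 13 ⇐ isobutyrylphloroglucinol 3 + bis-electrophile 11 in a one-pot dearomative [5+1] spiroannulation (C-Michael addition, then Pd-allyl closure at the same arene carbon).
4. 11 ⇐ cyclopent-2-enone by asymmetric alkenyl 1,4-addition, Mannich methylenation and allylic chlorination; 3 ⇐ phloroglucinol.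
5. Ring order: ring C is bought, ring A (the arene) is acylated, ring B and the spiro centre form in the key step as ring A loses aromaticity.

Assumption: enolised triones are drawn as one tautomer, and in the two ligand-controlled steps (2 and 4) the ligand antipode named is taken as the matched one (its mirror image is used if the measured sense is opposite).

Locants used below: spiro[cyclohexane-1,5'-indene]; C2 is the ring carbonyl next to the acyl-bearing carbon C3, C5 the carbon that ends up diprenylated, C6 the carbonyl between C1 and C5.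

**Step 1**
Reactants: 1 phloroglucinol; 2 isobutyryl chloride
Product: 3 2-methyl-1-(2,4,6-trihydroxyphenyl)propan-1-one
Conditions: AlCl3 (4 equiv), PhNO2–CH2Cl2, 0 to 45 °C; aq. HCl
Reagents that add atoms: none
Why: Friedel–Crafts C-acylation of the electron-rich arene stops at the mono-ketone because the chelated aryl ketone is deactivated; no stereocentre is formed.

**Step 2**
Reactants: 4 cyclopent-2-en-1-one; 5 isopropenylmagnesium bromide
Product: 10 (R)-2-methylidene-3-(prop-1-en-2-yl)cyclopentan-1-one, via chloro(isopropenyl)zirconocene 6 (not isolated), via zirconium enolate 7 (not isolated), via Mannich base 8 (not isolated), via methiodide 9 (not isolated)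
Conditions: Cp2ZrCl2 (1.25 equiv), 5 (1.2 equiv), THF, 0 °C; then 4, [Rh(cod)(MeCN)2]BF4 (5 mol %), (S)-BINAP (6 mol %), 20 °C; then CH2=NMe2+ I− (1.5 equiv), 0 to 20 °C; then MeI; then aq. NaHCO3; used at once as a cold solution
Reagents that add atoms: N,N-dimethylmethyleneiminium iodide (Eschenmoser's salt), C=[N+](C)C.[I-]
Why: Rhodium/BINAP-catalysed asymmetric 1,4-addition of the alkenylzirconocene (Hayashi–Miyaura-type conjugate addition) delivers isopropenyl to one enone face and sets C3 (the only stereocentre made by an external catalyst on this fragment), the regio-defined zirconium enolate is trapped at C2 in a Mannich reaction, and Hofmann-type elimination of the methiodide unveils the exocyclic enone.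

**Step 3**
Reactants: 10 (R)-2-methylidene-3-(prop-1-en-2-yl)cyclopentan-1-one
Product: 11 (S)-3-(3-chloroprop-1-en-2-yl)-2-methylidenecyclopentan-1-one
Conditions: Ca(OCl)2 (0.6 equiv), solid CO2, CH2Cl2–H2O, 0 °C
Reagents that add atoms: calcium hypochlorite Ca(OCl)2, [Ca+2].[O-]Cl.[O-]Cl
Why: Ene-type allylic chlorination by HOCl attacks only the electron-rich 1,1-disubstituted alkene (Cl to the CH2 terminus, loss of a methyl proton) while the electron-poor enone alkene is inert; the stereocentre is untouched (descriptor changes by priority only).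

**Step 4**
Reactants: 3 2-methyl-1-(2,4,6-trihydroxyphenyl)propan-1-one; 11 (S)-3-(3-chloroprop-1-en-2-yl)-2-methylidenecyclopentan-1-one
Product: 13 (1S,3a'R,7a'S)-4-hydroxy-7'-methylidene-3-(2-methylpropanoyl)octahydrospiro[cyclohex-3-ene-1,5'-indene]-2,3',6-trione, via Michael adduct 12 (not isolated)
Conditions: 3 (1.3 equiv), Cs2CO3 (0.1 equiv), THF, 0 °C; then Pd2(dba)3·CHCl3 (2.5 mol %), (R,R)-DACH-phenyl Trost ligand (7.5 mol %), Cs2CO3 (1.1 equiv), THF–CH2Cl2, 0.02 M, 0 to 20 °C
Reagents that add atoms: none
Why: Proposed new method: base-mediated C-Michael addition of the phloroglucinol to the exocyclic enone gives, after enolate protonation, the thermodynamic trans-2,3-disubstituted cyclopentanone (sets C3a'), then zerovalent palladium ionises the 2-substituted allyl chloride and the same, now fully substituted, arene carbon attacks the π-allyl terminus to close the six-membered ring B with loss of aromaticity, the Trost ligand pocket choosing the face of the planar phloroglucinolate so that C6 ends axial and C2 equatorial on ring B (1S); the closest known reactions are palladium-catalysed dearomative conjunctive allylic annulation of acylphloroglucinols and Trost-ligand-controlled allylic dearomatisation of phenols and naphthols.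

**Step 5**
Reactants: 13 (1S,3a'R,7a'S)-4-hydroxy-7'-methylidene-3-(2-methylpropanoyl)octahydrospiro[cyclohex-3-ene-1,5'-indene]-2,3',6-trione
Product: 14 (1S,3'S,3a'R,7a'S)-3',4-dihydroxy-3'-methyl-7'-methylidene-3-(2-methylpropanoyl)octahydrospiro[cyclohex-3-ene-1,5'-indene]-2,6-dione
Conditions: MeTi(OiPr)3 (6 equiv), THF–CH2Cl2, −30 to 20 °C; aq. NH4Cl
Reagents that add atoms: methyltitanium triisopropoxide MeTi(OiPr)3, C[Ti](OC(C)C)(OC(C)C)OC(C)C
Why: 1,2-Addition of the non-basic organotitanium reagent to the only free ketone (the trione carbonyls are masked as titanium enolates, and no enolisation means no retro-Michael or epimerisation): the bulky reagent approaches the cyclopentanone from the face away from the two syn-axial hydrogens H-7a' and H-4'ax, placing methyl trans and OH cis to the C4' branch (3'S).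

**Step 6**
Reactants: 14 (1S,3'S,3a'R,7a'S)-3',4-dihydroxy-3'-methyl-7'-methylidene-3-(2-methylpropanoyl)octahydrospiro[cyclohex-3-ene-1,5'-indene]-2,6-dione
Product: 16 (1S,3'S,3a'R,7'S,7a'S)-3',4,7'-trihydroxy-3',7'-dimethyl-3-(2-methylpropanoyl)octahydrospiro[cyclohex-3-ene-1,5'-indene]-2,6-dione, via hydroperoxide 15 (not isolated)
Conditions: Mn(dpm)3 (20 mol %), PhSiH3 (2.5 equiv), O2 (1 atm), iPrOH–CH2Cl2, 0 °C; then PPh3
Reagents that add atoms: dioxygen, O=O
Why: Mukaiyama hydration (metal-hydride hydrogen-atom transfer) puts H on the exocyclic CH2 and the tertiary C7' radical is captured by O2 from the equatorial direction because the axial face is screened 1,3-diaxially by the axial C6 carbonyl of the spiro ring, giving equatorial OH and axial methyl (7'S) after phosphine reduction of the hydroperoxide.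

**Step 7**
Reactants: 16 (1S,3'S,3a'R,7'S,7a'S)-3',4,7'-trihydroxy-3',7'-dimethyl-3-(2-methylpropanoyl)octahydrospiro[cyclohex-3-ene-1,5'-indene]-2,6-dione; 17 prenyl bromide
Product: 19 (1S,3'S,3a'R,7'S,7a'S)-3',4,7'-trihydroxy-3',7'-dimethyl-5,5-bis(3-methylbut-2-en-1-yl)-3-(2-methylpropanoyl)octahydrospiro[cyclohex-3-ene-1,5'-indene]-2,6-dione, via monoprenyl enol 18 (not isolated)
Conditions: 17 (2.6 equiv), 10 % aq. KOH, 0 to 20 °C
Reagents that add atoms: none
Why: Twofold alkylative C-prenylation of the vinylogous acid at its only remaining enolisable ring carbon C5 (lupulone-type gem-diprenylation, C-alkylation favoured for the hydrogen-bonded enolate in water); no stereocentre is touched and the tertiary alcohols are inert.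

**Compound list**
1 | phloroglucinol | Oc1cc(O)cc(O)c1 | starting material
2 | isobutyryl chloride | CC(C)C(Cl)=O | starting material
3 | 2-methyl-1-(2,4,6-trihydroxyphenyl)propan-1-one | CC(C)C(=O)c1c(O)cc(O)cc1O | intermediate
4 | cyclopent-2-en-1-one | O=C1C=CCC1 | starting material
5 | isopropenylmagnesium bromide | CC(=C)[Mg]Br | starting material
6 | chloro(isopropenyl)zirconocene Cp2Zr(Cl)(C(Me)=CH2) | CC(=C)[Zr](Cl)(C1C=CC=C1)C1C=CC=C1 | intermediate
7 | chloro{[(3S)-3-(prop-1-en-2-yl)cyclopent-1-en-1-yl]oxy}zirconocene | Cl[Zr](OC1=C[C@H](CC1)C(C)=C)(C1C=CC=C1)C1C=CC=C1 | intermediate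
8 | (2S,3S)-2-[(dimethylamino)methyl]-3-(prop-1-en-2-yl)cyclopentan-1-one (trans) | CN(C)C[C@@H]1[C@H](CCC1=O)C(C)=C | intermediate
9 | trimethylammonium iodide (methiodide) of 8 | C[N+](C)(C)C[C@@H]1[C@H](CCC1=O)C(C)=C.[I-] | intermediate
10 | (R)-2-methylidene-3-(prop-1-en-2-yl)cyclopentan-1-one | C=C1[C@H](CCC1=O)C(C)=C | intermediate
11 | (S)-3-(3-chloroprop-1-en-2-yl)-2-methylidenecyclopentan-1-one | C=C1[C@H](CCC1=O)C(=C)CCl | intermediate
12 | 1-(3-{[(1R,2S)-2-(3-chloroprop-1-en-2-yl)-5-oxocyclopentyl]methyl}-2,4,6-trihydroxyphenyl)-2-methylpropan-1-one | CC(C)C(=O)c1c(O)cc(O)c(C[C@@H]2[C@H](CCC2=O)C(=C)CCl)c1O | intermediate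
13 | (1S,3a'R,7a'S)-4-hydroxy-7'-methylidene-3-(2-methylpropanoyl)octahydrospiro[cyclohex-3-ene-1,5'-indene]-2,3',6-trione (trans-fused, C6 axial on ring B) | C1C(=O)[C@@]2(C[C@@H]3[C@H](CCC3=O)C(=C)C2)C(=O)C(C(=O)C(C)C)=C1O | intermediate
14 | (1S,3'S,3a'R,7a'S)-3',4-dihydroxy-3'-methyl-7'-methylidene-3-(2-methylpropanoyl)octahydrospiro[cyclohex-3-ene-1,5'-indene]-2,6-dione | C1C(=O)[C@@]2(C[C@@H]3[C@H](CC[C@]3(C)O)C(=C)C2)C(=O)C(C(=O)C(C)C)=C1O | intermediate
15 | (1S,3'S,3a'R,7'S,7a'S)-7'-hydroperoxy-3',4-dihydroxy-3',7'-dimethyl-3-(2-methylpropanoyl)octahydrospiro[cyclohex-3-ene-1,5'-indene]-2,6-dione | C1C(=O)[C@@]2(C[C@@H]3[C@H](CC[C@]3(C)O)[C@@](C)(OO)C2)C(=O)C(C(=O)C(C)C)=C1O | intermediate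
16 | (1S,3'S,3a'R,7'S,7a'S)-3',4,7'-trihydroxy-3',7'-dimethyl-3-(2-methylpropanoyl)octahydrospiro[cyclohex-3-ene-1,5'-indene]-2,6-dione | C1C(=O)[C@@]2(C[C@@H]3[C@H](CC[C@]3(C)O)[C@@](C)(O)C2)C(=O)C(C(=O)C(C)C)=C1O | intermediate
17 | prenyl bromide (1-bromo-3-methylbut-2-ene) | CC(C)=CCBr | starting material
18 | 5-mono(3-methylbut-2-en-1-yl) derivative of 16, enol form, same configuration at all five stereocentres | CC(C)=CCC1=C(O)C(C(=O)C(C)C)=C(O)[C@]2(C[C@@H]3[C@H](CC[C@]3(C)O)[C@@](C)(O)C2)C1=O | intermediate
19 | (1S,3'S,3a'R,7'S,7a'S)-3',4,7'-trihydroxy-3',7'-dimethyl-5,5-bis(3-methylbut-2-en-1-yl)-3-(2-methylpropanoyl)octahydrospiro[cyclohex-3-ene-1,5'-indene]-2,6-dione | CC(C)=CCC1(CC=C(C)C)C(=O)[C@@]2(C[C@@H]3[C@H](CC[C@]3(C)O)[C@@](C)(O)C2)C(=O)C(C(=O)C(C)C)=C1O | target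

**Totals and risks**

Total step count: 7. Longest linear sequence: 6 (steps 2 to 7, from cyclopent-2-en-1-one).

Most likely to fail, first: step 4. The spiro centre differs only in remote substituents, so its control rests entirely on the ligand, and O-allylation or intermolecular allylation can compete. Fallback: set out from 3 and 10 (skipping the chlorination). A Cs2CO3-catalysed Michael addition gives the isopropenyl Michael adduct F1. Mn(OAc)3·2H2O and Cu(OAc)2 in AcOH then effect a dearomative oxidative radical cyclisation, 6-endo onto the 1,1-disubstituted alkene, with oxidative elimination to the exocyclic methylene. This gives 13 together with the spiro epimer F2, which is removed by chromatography, and the route resumes at 13. This fallback does not control the spiro centre; it relies on separation.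

Second: step 5. The hindered ring-fusion cyclopentanone may react slowly with the titanium reagent, and the facial preference on the trans-hydrindanone is an argument from analogy with equatorial attack on cyclohexanones. Fallback: set out from 12, isolated by stopping step 4 before palladium is added. MeMgBr with CeCl3 in THF at −78 °C adds to the monocyclic trans-2,3-disubstituted cyclopentanone anti to its 2-arylmethyl substituent and gives the tertiary carbinol F3. Ring closure under the palladium conditions of step 4 then delivers 14 directly, where the route continues.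

Third: step 6. The enolised trione with a free ring CH is easily oxidised under radical/O2 conditions and may bind the manganese catalyst. Fallback: set out from 14 and reverse the order. Double prenylation with 17 in aqueous KOH gives the diprenyl exocyclic alkene F4. Oxymercuration with Hg(OAc)2 (1.0 equiv) in THF–H2O is selective for the 1,1-disubstituted alkene over the trisubstituted prenyl alkenes, and water attacks equatorially for the same 1,3-diaxial reason. This gives the organomercurial F5, and NaBH4 in aqueous NaOH demercurates it to the target 19.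

Further compounds
F1 | step 4 | 1-(2,4,6-trihydroxy-3-{[(1R,2S)-5-oxo-2-(prop-1-en-2-yl)cyclopentyl]methyl}phenyl)-2-methylpropan-1-one | CC(C)C(=O)c1c(O)cc(O)c(C[C@@H]2[C@H](CCC2=O)C(C)=C)c1O
F2 | step 4 | (1R,3a'R,7a'S) spiro epimer of 13 | C1C(=O)[C@]2(C[C@@H]3[C@H](CCC3=O)C(=C)C2)C(=O)C(C(=O)C(C)C)=C1O
F3 | step 5 | 1-(3-{[(1R,2S,5S)-2-(3-chloroprop-1-en-2-yl)-5-hydroxy-5-methylcyclopentyl]methyl}-2,4,6-trihydroxyphenyl)-2-methylpropan-1-one | CC(C)C(=O)c1c(O)cc(O)c(C[C@@H]2[C@H](CC[C@]2(C)O)C(=C)CCl)c1O
F4 | step 6 | 5,5-bis(3-methylbut-2-en-1-yl) derivative of 14 (7'-methylidene analogue of 19) | CC(C)=CCC1(CC=C(C)C)C(=O)[C@@]2(C[C@@H]3[C@H](CC[C@]3(C)O)C(=C)C2)C(=O)C(C(=O)C(C)C)=C1O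
F5 | step 6 | 7'-[(acetoxymercurio)methyl] analogue of 19 | CC(C)=CCC1(CC=C(C)C)C(=O)[C@@]2(C[C@@H]3[C@H](CC[C@]3(C)O)[C@@](C[Hg]OC(C)=O)(O)C2)C(=O)C(C(=O)C(C)C)=C1O
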